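**Plan**

- Numbered from the lactone carbonyl (C1; ring O on C5; carbinols C7, C9, C11; nonyl C12–C20), the target is a decanoyl starter plus five acetate units. C3 alone stays a ketone and the C5 oxygen lies δ to C1, so a 5-hydroxy-3-oxo thioester must close to the six-membered ring O1–C1–C2–C3–C4–C5.
- Retrosynthesis: O5–C1 and C2–C3 are cut together (lactonisation after a decarboxylative Claisen), then C4–C5, C6–C7 and C8–C9, each a two-carbon Claisen disconnection, back to methyl 3-oxododecanoate.
- Forward: the chain grows from the C9–C20 β-keto ester by C8–C9 (step 2, lithium enolate), C6–C7 (step 5, malonate half ester), C4–C5 (step 7, magnesium enolate) and C2–C3 (step 11); the only ring forms last, in the same flask.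
- Stereochemistry: C11 by hydrogenation with RuCl2[(S)-BINAP]; C9 syn to C11 by Narasaka–Prasad reduction; C7 anti to C9 by hydrogenation with RuCl2[(R)-BINAP]; C5 syn to C7 by a second Narasaka–Prasad reduction.
- Carbinols travel as TBS ethers; the silyl triflate that protects each diol also turns the tert-butyl ester into a silyl ester that mild carbonate frees as the acid, and aqueous HF removes all four silyl groups in the last step.

Key step: step 11

Remark: the ring is taken as the 4-hydroxy enol tautomer shown, the stable form of this 3-oxo-δ-lactone. TBS = tert-butyldimethylsilyl; BINAP = 2,2'-bis(diphenylphosphino)-1,1'-binaphthyl. CIP descriptors change along the route only because silylation and chain extension alter priorities; no centre is inverted.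

**Route**

Step 1
Reactants: 1 methyl 3-oxododecanoate
Product: 2 methyl (3S)-3-hydroxydodecanoate
Conditions: RuCl2[(S)-BINAP] (0.5 mol%), H2 (50 atm), MeOH, 50 °C
Reagents that add atoms: none
Why: Noyori asymmetric hydrogenation of a β-keto ester, in which the substrate chelates the RuCl2[(S)-BINAP] catalyst through both carbonyls and the (S)-ligand directs hydride to the face that gives the (3S)-alcohol (C11 of the target).

Step 2
Reactants: 2 methyl (3S)-3-hydroxydodecanoate; 3 tert-butyl acetate
Product: 5 tert-butyl (5S)-5-hydroxy-3-oxotetradecanoate, via lithium enolate of tert-butyl acetate 4 (not isolated)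
Conditions: 3 (3.5 equiv), LiN(iPr)2 (3.5 equiv), THF, −78 °C; then 2, −78 → −20 °C; aq. NH4Cl
Reagents that add atoms: none
Why: Crossed Claisen condensation of a β-hydroxy ester, in which excess enolate first forms the lithium alkoxide that activates the neighbouring ester and then acylates on carbon, the product being stored as its enolate so that no second addition occurs, while the tert-butyl ester does not self-condense and the carbinol centre is untouched.

Step 3
Reactants: 5 tert-butyl (5S)-5-hydroxy-3-oxotetradecanoate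
Product: 7 tert-butyl (3S,5S)-3,5-dihydroxytetradecanoate, via diethylboron chelate 6 (not isolated)
Conditions: Et2BOMe (1.1 equiv), THF/MeOH (4:1), −78 °C; NaBH4, −78 °C; AcOH, then MeOH co-evaporation
Reagents that add atoms: none
Why: Narasaka–Prasad reduction, in which boron ties the C5 oxygen and the C3 ketone into a six-membered half-chair with the alkyl chain equatorial and external axial hydride delivery gives the 1,3-syn diol (C9 of the target syn to C11).

Step 4
Reactants: 7 tert-butyl (3S,5S)-3,5-dihydroxytetradecanoate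
Product: 10 (3S,5S)-3,5-bis(TBSO)tetradecanoic acid, via bis-silyl tert-butyl ester 8 (not isolated), via silyl ester 9 (not isolated)
Conditions: TBSOTf (4 equiv), 2,6-lutidine (6 equiv), CH2Cl2, −78 °C → rt; then K2CO3, MeOH/THF/H2O, 0 °C; pH 4 work-up
Reagents that add atoms: tert-butyldimethylsilyl trifluoromethanesulfonate (TBSOTf), CC(C)(C)[Si](C)(C)OS(=O)(=O)C(F)(F)F
Why: Silyl triflate silylation of both carbinols followed by silyl-triflate cleavage of the tert-butyl ester (O-silylation of the ester carbonyl, loss of 2-methylpropene) should give silyl ester 9, and mild carbonate hydrolysis cleaves only that silyl ester, so the acid is unmasked without touching the ethers or the stereocentres.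

Step 5
Reactants: 10 (3S,5S)-3,5-bis(TBSO)tetradecanoic acid; 11 potassium 3-ethoxy-3-oxopropanoate (potassium ethyl malonate)
Product: 13 ethyl (5S,7S)-5,7-bis(TBSO)-3-oxohexadecanoate, via acyl imidazolide 12 (not isolated)
Conditions: carbonyldiimidazole (1.2 equiv), THF, rt; then 11, MgCl2, Et3N, MeCN, rt → 40 °C; aq. NH4Cl
Reagents that add atoms: none
Why: Masamune–Brooks decarboxylative Claisen condensation, in which the magnesium-chelated malonate half ester is C-acylated by the acyl imidazolide and loses CO2 to give the β-keto ester under near-neutral conditions that leave the β-silyloxy group in place.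

Step 6
Reactants: 13 ethyl (5S,7S)-5,7-bis(TBSO)-3-oxohexadecanoate
Product: 14 ethyl (3R,5R,7S)-3-hydroxy-5,7-bis(TBSO)hexadecanoate
Conditions: RuCl2[(R)-BINAP] (1 mol%), H2 (10 atm), EtOH, 40 °C
Reagents that add atoms: none
Why: Noyori asymmetric hydrogenation under catalyst control, in which the (R)-ligand gives the (3R)-alcohol that is 1,3-anti to the C5 silyloxy group (C7 of the target anti to C9), with ethanol at moderate temperature chosen to avoid transesterification and spare the silyl ethers.

Step 7
Reactants: 14 ethyl (3R,5R,7S)-3-hydroxy-5,7-bis(TBSO)hexadecanoate; 3 tert-butyl acetate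
Product: 16 tert-butyl (5R,7R,9S)-5-hydroxy-7,9-bis(TBSO)-3-oxooctadecanoate, via chloromagnesium enolate of tert-butyl acetate 15 (not isolated)
Conditions: iPr2NMgCl (4.5 equiv; made from iPrMgCl and iPr2NH, THF, 40 °C), THF, −20 °C; then 3 (3.5 equiv) and 14 added together dropwise, −20 → 0 °C; aq. NH4Cl
Reagents that add atoms: none
Why: Crossed Claisen condensation through a magnesium enolate made with a Hauser base (chloromagnesium diisopropylamide), in which the base first turns the C3 hydroxyl of 14 into its chloromagnesium alkoxide, this chelate activates the ethyl ester towards C-acylation of enolate 15, the β-keto ester is held as its magnesium enolate so that no second addition follows, and the covalent magnesium alkoxide should resist silyl transfer from the neighbouring ether at a temperature that needs no deep cooling.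

Step 8
Reactants: 16 tert-butyl (5R,7R,9S)-5-hydroxy-7,9-bis(TBSO)-3-oxooctadecanoate
Product: 18 tert-butyl (3R,5S,7R,9S)-3,5-dihydroxy-7,9-bis(TBSO)octadecanoate, via diethylboron chelate 17 (not isolated)
Conditions: Et2BOMe (1.1 equiv), THF/MeOH (4:1), −78 °C; NaBH4, −78 °C; AcOH, then MeOH co-evaporation
Reagents that add atoms: none
Why: Narasaka–Prasad reduction, in which the boron chelate between the free C5 hydroxyl and the C3 ketone directs external hydride to give the 1,3-syn diol (C5 of the target syn to C7).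

Step 9
Reactants: 18 tert-butyl (3R,5S,7R,9S)-3,5-dihydroxy-7,9-bis(TBSO)octadecanoate
Product: 21 (3R,5R,7S,9S)-3,5,7,9-tetrakis(TBSO)octadecanoic acid, via tetrakis-silyl tert-butyl ester 19 (not isolated), via silyl ester 20 (not isolated)
Conditions: TBSOTf (5 equiv), 2,6-lutidine (8 equiv), CH2Cl2, −78 °C → rt; then K2CO3, MeOH/THF/H2O, 0 °C; pH 4 work-up
Reagents that add atoms: tert-butyldimethylsilyl trifluoromethanesulfonate (TBSOTf), CC(C)(C)[Si](C)(C)OS(=O)(=O)C(F)(F)F
Why: Silyl triflate silylation and silyl-triflate cleavage of the tert-butyl ester as in step 4, followed by selective hydrolysis of the silyl ester, should give the fully protected C3–C20 acid.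

Step 10
Reactants: 22 Meldrum's acid (2,2-dimethyl-1,3-dioxane-4,6-dione); 23 ethanethiol
Product: 24 3-(ethylsulfanyl)-3-oxopropanoic acid
Conditions: 23 (1.5 equiv), toluene, 85 °C, sealed tube
Reagents that add atoms: none
Why: Thiolysis of Meldrum's acid, in which the thiol opens the activated cyclic diester at one carbonyl and acetone is lost, the standard preparation of malonic acid half thioesters.

Step 11
Reactants: 21 (3R,5R,7S,9S)-3,5,7,9-tetrakis(TBSO)octadecanoic acid; 24 3-(ethylsulfanyl)-3-oxopropanoic acid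
Product: 29 (6R)-4-hydroxy-6-[(2R,4S,6S)-2,4,6-trihydroxypentadecyl]-5,6-dihydro-2H-pyran-2-one, via magnesium half-thioester malonate 25 (not isolated), via acyl imidazolide 26 (not isolated), via silylated 3-oxo thioester 27 (not isolated), via tetrahydroxy 3-oxo thioester 28 (not isolated)
Conditions: 24 (2.2 equiv), Mg(OEt)2 (1.1 equiv), THF, rt, evaporate; 21, carbonyldiimidazole (1.2 equiv), THF, rt; combine, rt → 35 °C; dilute aq. HCl wash; then 48% aq. HF, MeCN, 0 °C → rt
Reagents that add atoms: none
Why: Magnesium ethoxide converts 24 into the chelated magnesium malonate 25, whose carbon attacks the acyl imidazolide 26 and, by loss of CO2, gives the 3-oxo thioester 27 with the new C2–C3 bond, which is the Masamune–Brooks decarboxylative Claisen condensation of a malonic half thioester. Aqueous HF then cleaves the four silyl ethers to 28, and the freed C5 hydroxyl adds to the thioester carbonyl C1 and expels ethanethiol, the known lactonisation of 5-hydroxy-3-oxo (thio)esters to 4-hydroxy-5,6-dihydropyran-2-ones. The single ring closes in the 6-exo-trig mode. No stereocentre is created, and C5 keeps its configuration because only its O–H bond reacts. The step needs C-acylation in place of O-acylation, secured by the magnesium chelate of the malonate, and closure through O5 in place of O7, O9 or O11, secured by ring size (O7 would give an eight-membered lactone, and its six-membered hemiketal at C3 stays reversible in aqueous acid). The thioester is acylating enough to close at room temperature, which should spare the 3-oxo acid stage from decarboxylation and the C5 oxygen from elimination.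

**Compound list**

1 | methyl 3-oxododecanoate | CCCCCCCCCC(=O)CC(=O)OC | starting material
2 | methyl (3S)-3-hydroxydodecanoate | CCCCCCCCC[C@H](O)CC(=O)OC | intermediate
3 | tert-butyl acetate | CC(=O)OC(C)(C)C | starting material
4 | lithium enolate of tert-butyl acetate (lithium 1-tert-butoxyethen-1-olate; formed in the flask) | [Li+].C=C([O-])OC(C)(C)C | intermediate
5 | tert-butyl (5S)-5-hydroxy-3-oxotetradecanoate | CCCCCCCCC[C@H](O)CC(=O)CC(=O)OC(C)(C)C | intermediate
6 | tert-butyl (5S)-5-[(diethylboranyl)oxy]-3-oxotetradecanoate (boron chelated by the C3 ketone; formed in the flask) | CCCCCCCCC[C@H](OB(CC)CC)CC(=O)CC(=O)OC(C)(C)C | intermediate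
7 | tert-butyl (3S,5S)-3,5-dihydroxytetradecanoate | CCCCCCCCC[C@H](O)C[C@H](O)CC(=O)OC(C)(C)C | intermediate
8 | tert-butyl (3S,5S)-3,5-bis(TBSO)tetradecanoate (formed in the flask) | CCCCCCCCC[C@H](O[Si](C)(C)C(C)(C)C)C[C@H](O[Si](C)(C)C(C)(C)C)CC(=O)OC(C)(C)C | intermediate
9 | tert-butyldimethylsilyl (3S,5S)-3,5-bis(TBSO)tetradecanoate (formed in the flask) | CCCCCCCCC[C@H](O[Si](C)(C)C(C)(C)C)C[C@H](O[Si](C)(C)C(C)(C)C)CC(=O)O[Si](C)(C)C(C)(C)C | intermediate
10 | (3S,5S)-3,5-bis(TBSO)tetradecanoic acid | CCCCCCCCC[C@H](O[Si](C)(C)C(C)(C)C)C[C@H](O[Si](C)(C)C(C)(C)C)CC(=O)O | intermediate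
11 | potassium 3-ethoxy-3-oxopropanoate (potassium ethyl malonate) | CCOC(=O)CC(=O)[O-].[K+] | starting material
12 | 1-[(3S,5S)-3,5-bis(TBSO)tetradecanoyl]-1H-imidazole (formed in the flask) | CCCCCCCCC[C@H](O[Si](C)(C)C(C)(C)C)C[C@H](O[Si](C)(C)C(C)(C)C)CC(=O)n1ccnc1 | intermediate
13 | ethyl (5S,7S)-5,7-bis(TBSO)-3-oxohexadecanoate | CCCCCCCCC[C@H](O[Si](C)(C)C(C)(C)C)C[C@H](O[Si](C)(C)C(C)(C)C)CC(=O)CC(=O)OCC | intermediate
14 | ethyl (3R,5R,7S)-3-hydroxy-5,7-bis(TBSO)hexadecanoate | CCCCCCCCC[C@H](O[Si](C)(C)C(C)(C)C)C[C@H](O[Si](C)(C)C(C)(C)C)C[C@@H](O)CC(=O)OCC | intermediate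
15 | chloromagnesium enolate of tert-butyl acetate (chloromagnesium 1-tert-butoxyethen-1-olate, ClMgOC(=CH2)OC(CH3)3; formed in the flask) | C=C([O-])OC(C)(C)C.[Mg+2].[Cl-] | intermediate
16 | tert-butyl (5R,7R,9S)-5-hydroxy-7,9-bis(TBSO)-3-oxooctadecanoate | CCCCCCCCC[C@H](O[Si](C)(C)C(C)(C)C)C[C@H](O[Si](C)(C)C(C)(C)C)C[C@@H](O)CC(=O)CC(=O)OC(C)(C)C | intermediate
17 | tert-butyl (5R,7R,9S)-5-[(diethylboranyl)oxy]-7,9-bis(TBSO)-3-oxooctadecanoate (boron chelated by the C3 ketone; formed in the flask) | CCCCCCCCC[C@H](O[Si](C)(C)C(C)(C)C)C[C@H](O[Si](C)(C)C(C)(C)C)C[C@@H](OB(CC)CC)CC(=O)CC(=O)OC(C)(C)C | intermediate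
18 | tert-butyl (3R,5S,7R,9S)-3,5-dihydroxy-7,9-bis(TBSO)octadecanoate | CCCCCCCCC[C@H](O[Si](C)(C)C(C)(C)C)C[C@H](O[Si](C)(C)C(C)(C)C)C[C@@H](O)C[C@@H](O)CC(=O)OC(C)(C)C | intermediate
19 | tert-butyl (3R,5R,7S,9S)-3,5,7,9-tetrakis(TBSO)octadecanoate (formed in the flask) | CCCCCCCCC[C@H](O[Si](C)(C)C(C)(C)C)C[C@H](O[Si](C)(C)C(C)(C)C)C[C@@H](O[Si](C)(C)C(C)(C)C)C[C@@H](O[Si](C)(C)C(C)(C)C)CC(=O)OC(C)(C)C | intermediate
20 | tert-butyldimethylsilyl (3R,5R,7S,9S)-3,5,7,9-tetrakis(TBSO)octadecanoate (formed in the flask) | CCCCCCCCC[C@H](O[Si](C)(C)C(C)(C)C)C[C@H](O[Si](C)(C)C(C)(C)C)C[C@@H](O[Si](C)(C)C(C)(C)C)C[C@@H](O[Si](C)(C)C(C)(C)C)CC(=O)O[Si](C)(C)C(C)(C)C | intermediate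
21 | (3R,5R,7S,9S)-3,5,7,9-tetrakis(TBSO)octadecanoic acid | CCCCCCCCC[C@H](O[Si](C)(C)C(C)(C)C)C[C@H](O[Si](C)(C)C(C)(C)C)C[C@@H](O[Si](C)(C)C(C)(C)C)C[C@@H](O[Si](C)(C)C(C)(C)C)CC(=O)O | intermediate
22 | Meldrum's acid (2,2-dimethyl-1,3-dioxane-4,6-dione) | CC1(C)OC(=O)CC(=O)O1 | starting material
23 | ethanethiol | CCS | starting material
24 | 3-(ethylsulfanyl)-3-oxopropanoic acid | CCSC(=O)CC(=O)O | intermediate
25 | magnesium bis[3-(ethylsulfanyl)-3-oxopropanoate] (formed in the flask) | CCSC(=O)CC(=O)[O-].CCSC(=O)CC(=O)[O-].[Mg+2] | intermediate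
26 | 1-[(3R,5R,7S,9S)-3,5,7,9-tetrakis(TBSO)octadecanoyl]-1H-imidazole (formed in the flask) | CCCCCCCCC[C@H](O[Si](C)(C)C(C)(C)C)C[C@H](O[Si](C)(C)C(C)(C)C)C[C@@H](O[Si](C)(C)C(C)(C)C)C[C@@H](O[Si](C)(C)C(C)(C)C)CC(=O)n1ccnc1 | intermediate
27 | S-ethyl (5R,7R,9S,11S)-5,7,9,11-tetrakis(TBSO)-3-oxoicosanethioate (formed in the flask) | CCCCCCCCC[C@H](O[Si](C)(C)C(C)(C)C)C[C@H](O[Si](C)(C)C(C)(C)C)C[C@@H](O[Si](C)(C)C(C)(C)C)C[C@@H](O[Si](C)(C)C(C)(C)C)CC(=O)CC(=O)SCC | intermediate
28 | S-ethyl (5R,7R,9S,11S)-5,7,9,11-tetrahydroxy-3-oxoicosanethioate (formed in the flask) | CCCCCCCCC[C@H](O)C[C@H](O)C[C@@H](O)C[C@@H](O)CC(=O)CC(=O)SCC | intermediate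
29 | (6R)-4-hydroxy-6-[(2R,4S,6S)-2,4,6-trihydroxypentadecyl]-5,6-dihydro-2H-pyran-2-one | CCCCCCCCC[C@H](O)C[C@H](O)C[C@@H](O)C[C@@H]1CC(O)=CC(=O)O1 | target

**Step count**

Total step count: 11. Longest linear sequence: 10 (steps 1–9 and 11).

**Steps most likely to fail**

Step 11. After desilylation, closure of O5 onto the thioester may be slow in the acidic medium while the C3 ketone sits reversibly as its hemiketal with O7. Alternatively, silanol may be lost by β-elimination from the acyl imidazolide before the malonate adds. The fallback sets out from 21 and comes back at 29. Acid 21 is activated as before to 26 and treated in THF at −78 °C with the lithium enolate 4, made from 3 and LiN(iPr)2, a direct Claisen in place of the decarboxylative one. This should give tert-butyl (5R,7R,9S,11S)-5,7,9,11-tetrakis(TBSO)-3-oxoicosanoate F1. 48% aq. HF in MeCN should then give tert-butyl (5R,7R,9S,11S)-5,7,9,11-tetrahydroxy-3-oxoicosanoate F2. Trifluoroacetic acid in CH2Cl2 cleaves the tert-butyl ester with closure of O5 onto C1 to give 29. C2–C3 and O5–C1 remain the bonds formed.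

Step 7. The magnesium enolate may condense with tert-butyl acetate itself faster than with the chelated ethyl ester, or the alkoxide may take over the neighbouring silyl group before acylation occurs. The fallback sets out from 14 and comes back at 16. LiOH in THF/H2O at 0 °C should give (3R,5R,7S)-3-hydroxy-5,7-bis(TBSO)hexadecanoic acid F3. Carbonyldiimidazole in THF at rt converts its carboxyl group into 1-[(3R,5R,7S)-3-hydroxy-5,7-bis(TBSO)hexadecanoyl]-1H-imidazole F4, which is not isolated. Potassium 3-tert-butoxy-3-oxopropanoate, MgCl2 and Et3N in MeCN then deliver 16 by a decarboxylative Claisen condensation as in step 5, so that no strong base meets the hydroxy silyl ether array.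

Step 6. Silyl ethers may be lost through HCl released from the RuCl2[(R)-BINAP] precatalyst in warm alcohol, or facial selectivity may be poor if the β-silyloxy centre opposes the catalyst. The fallback sets out from 13 and comes back at 14. NaBH4 in EtOH at −20 °C should give 14 together with its C3 epimer, ethyl (3S,5R,7S)-3-hydroxy-5,7-bis(TBSO)hexadecanoate F5. The epimers are separated by chromatography, and F5 is oxidised back to 13 with Dess–Martin periodinane and reduced again, so that material is funnelled to 14 without a chiral catalyst.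

Further compounds
F1 | step 11 | tert-butyl (5R,7R,9S,11S)-5,7,9,11-tetrakis(TBSO)-3-oxoicosanoate | CCCCCCCCC[C@H](O[Si](C)(C)C(C)(C)C)C[C@H](O[Si](C)(C)C(C)(C)C)C[C@@H](O[Si](C)(C)C(C)(C)C)C[C@@H](O[Si](C)(C)C(C)(C)C)CC(=O)CC(=O)OC(C)(C)C
F2 | step 11 | tert-butyl (5R,7R,9S,11S)-5,7,9,11-tetrahydroxy-3-oxoicosanoate | CCCCCCCCC[C@H](O)C[C@H](O)C[C@@H](O)C[C@@H](O)CC(=O)CC(=O)OC(C)(C)C
F3 | step 7 | (3R,5R,7S)-3-hydroxy-5,7-bis(TBSO)hexadecanoic acid | CCCCCCCCC[C@H](O[Si](C)(C)C(C)(C)C)C[C@H](O[Si](C)(C)C(C)(C)C)C[C@@H](O)CC(=O)O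
F4 | step 7 | 1-[(3R,5R,7S)-3-hydroxy-5,7-bis(TBSO)hexadecanoyl]-1H-imidazole | CCCCCCCCC[C@H](O[Si](C)(C)C(C)(C)C)C[C@H](O[Si](C)(C)C(C)(C)C)C[C@@H](O)CC(=O)n1ccnc1
F5 | step 6 | ethyl (3S,5R,7S)-3-hydroxy-5,7-bis(TBSO)hexadecanoate | CCCCCCCCC[C@H](O[Si](C)(C)C(C)(C)C)C[C@H](O[Si](C)(C)C(C)(C)C)C[C@H](O)CC(=O)OCC
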